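**Plan**

- Retrosynthesis: the C7 carbinol is traced to a C7 ketone (16). The carbocycle of 16 is then cut at C5–C6 and C8–C8a in one operation, giving formyl γ-pyrone 14 and the α-hydroxy-α′-aryloxy acetone 9. Compound 9 is cut at its ArO–CH2 bond into phenol 6 and a chloroacetone; 6 and 14 each go back to a methyl ketone and 3-phenylpropanoyl chloride.
- Enabling feature: the carbocycle (C4a, C5, C6, C7, C8, C8a) is fused to the γ-pyrone through C4a=C8a. C5 and C8a are therefore the aldehyde carbon and the β-carbon of a 3-formyl γ-pyrone, a 1,3-dielectrophile once C8a carries SMe. C6–C7–C8, oxygenated on every carbon, is a 1,3-dinucleophile when C7 is a ketone.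
- Forward order: the aryl chromone (benzene ring, then its pyranone by Claisen acylation and cyclodehydration); separately the monocyclic γ-pyrone (acylation–cyclisation, iodination, formylation); then the carbocycle by an aldol/addition–elimination [3+3] annulation; then ketone reduction.
- Stereochemistry: C5 and C6 come from a chiral dinuclear zinc catalyst (syn aldol, trans in the ring). C8 settles by equilibration next to the C7 ketone (aryloxy pseudoaxial). C7 comes from substrate-controlled axial hydride delivery.

Key step: step 9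

Assumption: the zinc catalyst is taken to add to the pyranone aldehyde as in its syn-aldols of α-hydroxy ketones with simple aldehydes; the ligand enantiomer that leads to 16 is chosen by trial.

**Route**

Step 1
Reactants: 1 2-methoxybenzene-1,4-diol
Product: 2 1-(2,5-dihydroxy-4-methoxyphenyl)ethan-1-one
Conditions: AcOH, ZnCl2, 120 °C
Reagents that add atoms: acetic acid, CC(=O)O
Why: Nencki-type Friedel–Crafts acylation should go to C5 of 1, the free position ortho to one hydroxyl and para to the methoxy group, and the resulting ortho-hydroxy ketone is held by an internal hydrogen bond.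

Step 2
Reactants: 2 1-(2,5-dihydroxy-4-methoxyphenyl)ethan-1-one
Product: 3 1-[2-hydroxy-4-methoxy-5-(methoxymethoxy)phenyl]ethan-1-one
Conditions: MOMCl (1.05 equiv), iPr2NEt, CH2Cl2, 0 °C
Reagents that add atoms: chloromethyl methyl ether, COCCl
Why: O-alkylation should take the 5-hydroxyl only, because the 2-hydroxyl is tied up in a hydrogen bond to the ketone and is much less nucleophilic.

Step 3
Reactants: 3 1-[2-hydroxy-4-methoxy-5-(methoxymethoxy)phenyl]ethan-1-one; 4 3-phenylpropanoyl chloride
Product: 6 6-hydroxy-7-methoxy-2-(2-phenylethyl)-4H-chromen-4-one, via aryl β-diketone 5 (not isolated)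
Conditions: LiN(SiMe3)2 (3.1 equiv), THF, −78 °C; 4, −78 °C to rt; aq. NH4Cl; then conc. HCl, MeOH, 65 °C
Reagents that add atoms: none
Why: Claisen-type C-acylation of the lithium phenoxide-enolate (the Baker–Venkataraman outcome) should give the 1,3-diketone, and acid then closes the chromone by cyclodehydration while cleaving the MOM acetal.

Step 4
Reactants: 6 6-hydroxy-7-methoxy-2-(2-phenylethyl)-4H-chromen-4-one; 7 3-chloro-2-oxopropyl acetate
Product: 8 3-{[7-methoxy-4-oxo-2-(2-phenylethyl)-4H-chromen-6-yl]oxy}-2-oxopropyl acetate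
Conditions: K2CO3, NaI (cat.), acetone, 40 °C
Reagents that add atoms: none
Why: Williamson ether synthesis of a phenoxide with an activated α-chloro ketone, with iodide catalysis, should be fast under conditions too mild to touch the acetate or the chromone.

Step 5
Reactants: 8 3-{[7-methoxy-4-oxo-2-(2-phenylethyl)-4H-chromen-6-yl]oxy}-2-oxopropyl acetate
Product: 9 1-hydroxy-3-{[7-methoxy-4-oxo-2-(2-phenylethyl)-4H-chromen-6-yl]oxy}propan-2-one
Conditions: AcCl (5 mol%), MeOH, 0 °C to rt
Reagents that add atoms: none
Why: Acid-catalysed transesterification should free the primary alcohol without the base that would isomerise the α-hydroxy ketone.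

Step 6
Reactants: 10 4,4-bis(methylsulfanyl)but-3-en-2-one; 4 3-phenylpropanoyl chloride
Product: 12 2-(methylsulfanyl)-6-(2-phenylethyl)-4H-pyran-4-one, via diketo ketene dithioacetal 11 (not isolated)
Conditions: LiN(SiMe3)2 (2.1 equiv), THF, −78 °C; 4, −78 to 0 °C; aq. NH4Cl; then TsOH·H2O (10 mol%), toluene, 80 °C
Reagents that add atoms: none
Why: Claisen-type C-acylation of the methyl ketone enolate should give the enolised β-diketone 11, whose enol oxygen adds 6-endo to the bis(methylsulfanyl) carbon under acid and expels methanethiol, the known route from acyl ketene dithioacetals to 2-(methylsulfanyl) pyranones and chromones.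

Step 7
Reactants: 12 2-(methylsulfanyl)-6-(2-phenylethyl)-4H-pyran-4-one
Product: 13 3-iodo-2-(methylsulfanyl)-6-(2-phenylethyl)-4H-pyran-4-one
Conditions: NIS (1.05 equiv), TFA (10 mol%), MeCN, 0 °C to rt
Reagents that add atoms: N-iodosuccinimide, O=C1CCC(=O)N1I
Why: Electrophilic iodination should go to C3, the α-carbon of the push–pull S,O-ketene acetal between the sulfur-bearing carbon and the carbonyl, which is more electron-rich than C5, as in the 3-iodination of chromones and the α-iodination of α-oxo ketene dithioacetals.

Step 8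
Reactants: 13 3-iodo-2-(methylsulfanyl)-6-(2-phenylethyl)-4H-pyran-4-one
Product: 14 2-(methylsulfanyl)-4-oxo-6-(2-phenylethyl)-4H-pyran-3-carbaldehyde
Conditions: Pd(PPh3)4 (5 mol%), CO (3 bar), Bu3SnH (1.1 equiv, slow addition), THF, 50 °C
Reagents that add atoms: carbon monoxide, [C-]#[O+]
Why: Palladium-catalysed reductive carbonylation of a vinyl iodide (oxidative addition of C–I to zerovalent palladium, CO insertion, hydride transfer from tin) should give the aldehyde, the C–S bond being far slower to add than C–I.

Step 9
Reactants: 14 2-(methylsulfanyl)-4-oxo-6-(2-phenylethyl)-4H-pyran-3-carbaldehyde; 9 1-hydroxy-3-{[7-methoxy-4-oxo-2-(2-phenylethyl)-4H-chromen-6-yl]oxy}propan-2-one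
Product: 16 (5S,6R,8R)-5,6-dihydroxy-8-{[7-methoxy-4-oxo-2-(2-phenylethyl)-4H-chromen-6-yl]oxy}-2-(2-phenylethyl)-5,6-dihydro-4H-chromene-4,7(8H)-dione, via syn-aldol adduct 15 (not isolated)
Conditions: Et2Zn (20 mol%), chiral 2,6-bis{[2-(hydroxydiphenylmethyl)pyrrolidin-1-yl]methyl}-4-methylphenol (10 mol%, the enantiomer that gives 5S,6R in 16), 4 Å MS, THF, −35 °C; then DBU (1.2 equiv), −35 to 0 °C; pH 7 buffer
Reagents that add atoms: none
Why: Proposed new method: the dinuclear zinc catalyst binds the α-hydroxy ketone of 9 as a five-membered chelate and enolises it only on the hydroxylated side, so the (Z)-zinc enediolate carbon (future C6) adds to the aldehyde of 14 (future C5), which is far more electrophilic than the push–pull C–SMe carbon, to give syn adduct 15; DBU then enolises the ArOCH2 side and that enolate carbon (future C8) attacks the sulfur-bearing pyranone carbon (future C8a) with loss of methanethiolate, restoring the γ-pyrone. The closest known reaction types are the zinc-catalysed direct syn-aldol of α-hydroxy ketones and the base-mediated [3+3] annulation of ketone 1,3-dinucleophiles with β-(methylsulfanyl) enals and α-oxo ketene dithioacetals, which normally runs on to an arene. The carbocycle closes by a 6-(enolendo)-endo-trig addition–elimination. C5 and C6 are set by the catalyst (syn aldol, 5S,6R, trans and diequatorial in the ring), and the epimerisable C8 should settle under the base with the aryloxy group pseudoaxial and trans to the C6 hydroxyl, where it avoids eclipsing the C7=O and C8a–O1 dipoles. The step needs the hydroxylated carbon to meet the aldehyde and the aryloxylated carbon to meet C8a, which chelation-directed enolisation and the reactivity gap between CHO and C–SMe should secure. It also needs C- over O-closure (O-closure would be 5-endo-trig) and no loss of water from C5, for which low temperature, about one equivalent of base that the released thiol buffers, and immediate reduction are relied on.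

Step 10
Reactants: 16 (5S,6R,8R)-5,6-dihydroxy-8-{[7-methoxy-4-oxo-2-(2-phenylethyl)-4H-chromen-6-yl]oxy}-2-(2-phenylethyl)-5,6-dihydro-4H-chromene-4,7(8H)-dione
Product: 17 (5S,6R,7S,8S)-5,6,7-trihydroxy-8-{[7-methoxy-4-oxo-2-(2-phenylethyl)-4H-chromen-6-yl]oxy}-2-(2-phenylethyl)-5,6,7,8-tetrahydro-4H-chromen-4-one
Conditions: NaBH4, CeCl3·7H2O, MeOH/THF, −78 °C
Reagents that add atoms: none
Why: Luche reduction: in the half-chair with the C5 and C6 hydroxyls pseudoequatorial and the C8 aryloxy group pseudoaxial, the small hydride should add axially to C7 on the face anti to the C8–O bond, giving the equatorial 7S alcohol (cis to C8–OAr, trans to C6–OH), while the vinylogous-ester carbonyls of both pyranone rings are left alone at −78 °C.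

**Compound list**

1 | 2-methoxybenzene-1,4-diol | COc1cc(O)ccc1O | starting material
2 | 1-(2,5-dihydroxy-4-methoxyphenyl)ethan-1-one | CC(=O)c1cc(O)c(OC)cc1O | intermediate
3 | 1-[2-hydroxy-4-methoxy-5-(methoxymethoxy)phenyl]ethan-1-one | CC(=O)c1cc(OCOC)c(OC)cc1O | intermediate
4 | 3-phenylpropanoyl chloride | O=C(Cl)CCc1ccccc1 | starting material
5 | 1-[2-hydroxy-4-methoxy-5-(methoxymethoxy)phenyl]-5-phenylpentane-1,3-dione (formed in the flask) | COCOc1cc(C(=O)CC(=O)CCc2ccccc2)c(O)cc1OC | intermediate
6 | 6-hydroxy-7-methoxy-2-(2-phenylethyl)-4H-chromen-4-one | COc1cc2oc(CCc3ccccc3)cc(=O)c2cc1O | intermediate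
7 | 3-chloro-2-oxopropyl acetate (1-acetoxy-3-chloroacetone) | CC(=O)OCC(=O)CCl | starting material
8 | 3-{[7-methoxy-4-oxo-2-(2-phenylethyl)-4H-chromen-6-yl]oxy}-2-oxopropyl acetate | COc1cc2oc(CCc3ccccc3)cc(=O)c2cc1OCC(=O)COC(C)=O | intermediate
9 | 1-hydroxy-3-{[7-methoxy-4-oxo-2-(2-phenylethyl)-4H-chromen-6-yl]oxy}propan-2-one | COc1cc2oc(CCc3ccccc3)cc(=O)c2cc1OCC(=O)CO | intermediate
10 | 4,4-bis(methylsulfanyl)but-3-en-2-one | CC(=O)C=C(SC)SC | starting material
11 | 1,1-bis(methylsulfanyl)-7-phenylhept-1-ene-3,5-dione (formed in the flask) | CSC(SC)=CC(=O)CC(=O)CCc1ccccc1 | intermediate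
12 | 2-(methylsulfanyl)-6-(2-phenylethyl)-4H-pyran-4-one | CSc1cc(=O)cc(CCc2ccccc2)o1 | intermediate
13 | 3-iodo-2-(methylsulfanyl)-6-(2-phenylethyl)-4H-pyran-4-one | CSc1oc(CCc2ccccc2)cc(=O)c1I | intermediate
14 | 2-(methylsulfanyl)-4-oxo-6-(2-phenylethyl)-4H-pyran-3-carbaldehyde | CSc1oc(CCc2ccccc2)cc(=O)c1C=O | intermediate
15 | 3-[(1S,2R)-1,2-dihydroxy-4-{[7-methoxy-4-oxo-2-(2-phenylethyl)-4H-chromen-6-yl]oxy}-3-oxobutyl]-2-(methylsulfanyl)-6-(2-phenylethyl)-4H-pyran-4-one (formed in the flask) | COc1cc2oc(CCc3ccccc3)cc(=O)c2cc1OCC(=O)[C@H](O)[C@@H](O)c1c(SC)oc(CCc2ccccc2)cc1=O | intermediate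
16 | (5S,6R,8R)-5,6-dihydroxy-8-{[7-methoxy-4-oxo-2-(2-phenylethyl)-4H-chromen-6-yl]oxy}-2-(2-phenylethyl)-5,6-dihydro-4H-chromene-4,7(8H)-dione (8R here is the same spatial arrangement as 8S in 17; only the priority ranking changes) | COc1cc2oc(CCc3ccccc3)cc(=O)c2cc1O[C@@H]1c2oc(CCc3ccccc3)cc(=O)c2[C@H](O)[C@@H](O)C1=O | intermediate
17 | (5S,6R,7S,8S)-5,6,7-trihydroxy-8-{[7-methoxy-4-oxo-2-(2-phenylethyl)-4H-chromen-6-yl]oxy}-2-(2-phenylethyl)-5,6,7,8-tetrahydro-4H-chromen-4-one | COc1cc2oc(CCc3ccccc3)cc(=O)c2cc1O[C@@H]1c2oc(CCc3ccccc3)cc(=O)c2[C@H](O)[C@@H](O)[C@@H]1O | target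

**Step count and risks**

Total steps: 10. Longest linear sequence: 7 (steps 1, 2, 3, 4, 5, 9, 10).

Steps most likely to fail:

1. Step 9 (proposed new method). After the aldol, base-induced retro-aldol or epimerisation at C6 may outrun ring closure, the C6 hydroxyl may close on C8a through oxygen, displacement of the methylsulfanyl group may be slow, and the β-hydroxy ketone may lose water from C5 and aromatise. The fallback uses known chemistry in separate stages and sets out from 14 and 9. The zinc-catalysed aldol is run alone and 15 is isolated. Its syn-diol is tied up with 2,2-dimethoxypropane and PPTS as the 5,6-O-isopropylidene sulfide F1. mCPBA (2.2 equiv, CH2Cl2, 0 °C) then gives the methyl sulfone F2, whose sulfinate is a far better leaving group. Cs2CO3 in MeCN at 0 °C closes the ring by the intramolecular addition–elimination known for 2-sulfonyl chromones and pyranones, giving the acetonide-protected ketone F3, with the acetonide blocking O-closure and loss of the C5 oxygen. NaBH4/CeCl3 as in step 10 gives the acetonide-protected triol F4, and PPTS in wet MeOH at 40 °C releases 17, where the fallback rejoins the route.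

2. Step 10. Hydride may be delivered with poor facial selectivity if the ring populates the other half-chair, and the basic borohydride medium may dehydrate 16 before it is reduced. The fallback replaces substrate control by reagent control in a slightly acidic medium: asymmetric transfer hydrogenation of 16 with RuCl(p-cymene)[TsNCH(Ph)CH(Ph)NH2] (the antipode matched to hydride delivery on the C7 face anti to the aryloxy group), HCO2H/Et3N, rt. This also tolerates epimerisation at C8 before reduction. It runs from 16 to 17 and makes no compound outside the list (F0).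

3. Step 8. Hydrodeiodination by the tin hydride may outrun CO insertion, and sulfur coordination may slow the palladium cycle. The fallback sets out from 12 and bypasses 13: Vilsmeier–Haack formylation (POCl3, DMF, 0 to 60 °C) at the same push–pull carbon gives the iminium chloride F5, which aqueous NaOAc hydrolyses to 14, where it rejoins the route.

**Further compounds**

F1 | step 9 | 5,6-O-isopropylidene derivative (acetonide) of 15 | COc1cc2oc(CCc3ccccc3)cc(=O)c2cc1OCC(=O)[C@@H]4OC(C)(C)O[C@H]4c1c(SC)oc(CCc2ccccc2)cc1=O
F2 | step 9 | methyl sulfone of F1 | COc1cc2oc(CCc3ccccc3)cc(=O)c2cc1OCC(=O)[C@@H]4OC(C)(C)O[C@H]4c1c(S(C)(=O)=O)oc(CCc2ccccc2)cc1=O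
F3 | step 9 | 5,6-O-isopropylidene derivative of 16 | COc1cc2oc(CCc3ccccc3)cc(=O)c2cc1O[C@@H]1c2oc(CCc3ccccc3)cc(=O)c2[C@@H]4OC(C)(C)O[C@H]4C1=O
F4 | step 9 | 5,6-O-isopropylidene derivative of 17 | COc1cc2oc(CCc3ccccc3)cc(=O)c2cc1O[C@@H]1c2oc(CCc3ccccc3)cc(=O)c2[C@@H]4OC(C)(C)O[C@H]4[C@@H]1O
F0 | step 10 | none | none
F5 | step 8 | N,N-dimethyl-1-[2-(methylsulfanyl)-4-oxo-6-(2-phenylethyl)-4H-pyran-3-yl]methaniminium chloride | CSc1oc(CCc2ccccc2)cc(=O)c1C=[N+](C)C.[Cl-]
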